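## Retrosynthetic overview
1. End game on the finished macrocycle: C16 primary alcohol → aldehyde → α-methylenation (C17) → acid → methyl ester.
2. 14-membered ring: the C6–C7 bond is made by intramolecular alkylation of a C5/C6 β-keto sulfone with a C7 allylic bromide, followed by desulfonylation.
3. Oxirane: the C12 tertiary alkoxide displaces a (13S)-mesylate with inversion. The C13–OH comes from reagent-controlled ketone reduction, and C8=C9 (E) from cross metathesis with methacrolein.
4. Key bond C1–C14: an intermolecular, amine-catalysed asymmetric Michael addition of β-keto ester fragment R (C9–C14) to enal fragment L (C1–C5, C15, C16). This step sets C1.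
5. Both fragments come from one acid, (S)-2-hydroxy-2-methylhex-5-enoic acid (Sharpless epoxidation of methallyl alcohol, then allyl Grignard opening), which supplies C4 and C12. Ring order: oxirane first (step 14), carbocycle second (step 19).

**Labels:** C1 is the ring CH bearing the acrylate. The ring continues C2, C3, C4 (C–OH), C5 (C=O), C6, C7, C8=C9, C10, C11, C12–C13 (oxirane), C14. The side chain is C15(=C17H2)–C16O2Me. The text uses these labels for all intermediates. Names of open-chain compounds carry their own chain locants.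

**Assumption:** the SMILES is read literally, that is (1S,4S,12S,13R), 8E, with C11 and C14 cis on the oxirane.

## Route

Step 1
Reactants: 1 2-methylprop-2-en-1-ol
Product: 2 (R)-(2-methyloxiran-2-yl)methanol [(R)-2-methylglycidol]
Conditions: Ti(OiPr)4 (5 mol%), D-(−)-diisopropyl tartrate (6 mol%), cumene hydroperoxide, 4 Å MS, CH2Cl2, −20 °C; distillation
Reagents that add atoms: cumene hydroperoxide CC(C)(OO)c1ccccc1
Why: Sharpless asymmetric epoxidation, in which the titanium–D-tartrate complex binds the allylic alcohol and delivers oxygen to one alkene face, setting (about 94% ee) the quaternary centre that becomes both C4 and C12.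

Step 2
Reactants: 2 (R)-2-methylglycidol
Product: 3 (S)-2-methylhex-5-ene-1,2-diol
Conditions: allylMgCl (2.5 equiv), CuI (copper monoiodide, 10 mol%), THF, −40 → 0 °C; aq. work-up
Reagents that add atoms: allylmagnesium chloride C=CC[Mg]Cl
Why: Copper-catalysed SN2 opening of the 2,2-disubstituted epoxide occurs only at the unhindered CH2 terminus, so the C–O bond at the stereocentre is untouched and the descriptor changes from R to S only through CIP ranking.

Step 3
Reactants: 3 (S)-2-methylhex-5-ene-1,2-diol
Product: 5 (S)-2-hydroxy-2-methylhex-5-enoic acid, via hydroxy aldehyde 4 (not isolated)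
Conditions: TEMPO (7 mol%), NaOCl (2 mol%), NaClO2 (2 equiv), MeCN–phosphate buffer pH 6.7, 35 °C
Reagents that add atoms: sodium chlorite [Na+].[O-]Cl=O
Why: TEMPO/chlorite oxidation takes only the primary alcohol through the aldehyde to the acid, since the tertiary alcohol cannot be oxidised and the near-neutral, hypochlorite-poor medium spares the terminal alkene and avoids glycol cleavage.

Step 4
Reactants: 5 (S)-2-hydroxy-2-methylhex-5-enoic acid
Product: 6 methyl (S)-2-hydroxy-2-methylhex-5-enoate
Conditions: MeI, K2CO3, DMF, rt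
Reagents that add atoms: iodomethane CI
Why: Carboxylate SN2 O-alkylation is chemoselective because the carboxylate is far more nucleophilic than the neutral tertiary alcohol under carbonate.

Step 5
Reactants: 6 methyl (S)-2-hydroxy-2-methylhex-5-enoate
Product: 7 methyl (S)-2-(tert-butyldimethylsilyloxy)-2-methylhex-5-enoate
Conditions: TBSOTf, 2,6-lutidine, CH2Cl2, 0 °C → rt
Reagents that add atoms: tert-butyldimethylsilyl triflate CC(C)(C)[Si](C)(C)OS(=O)(=O)C(F)(F)F
Why: A silyl triflate with a hindered pyridine base silylates even tertiary alcohols, giving a TBS ether that later survives the acid used to remove TES and keeps the C4 oxygen out of the acylation at C5.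

Step 6
Reactants: 7 methyl (S)-2-(tert-butyldimethylsilyloxy)-2-methylhex-5-enoate
Product: 8 methyl (2S,5E)-2-(tert-butyldimethylsilyloxy)-2-methyl-7-oxohept-5-enoate (fragment L)
Conditions: (E)-crotonaldehyde (5 equiv), second-generation Hoveyda–Grubbs catalyst [RuCl2(H2IMes)(=CH-C6H4-2-OiPr)] (3 mol%), CH2Cl2, 40 °C
Reagents that add atoms: (E)-crotonaldehyde C/C=C/C=O
Why: Olefin cross metathesis of an unhindered terminal alkene with the electron-poor partner crotonaldehyde favours the cross product and gives the E-enal under thermodynamic control while propene escapes.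

Step 7
Reactants: 5 (S)-2-hydroxy-2-methylhex-5-enoic acid
Product: 10 (S)-2-methyl-2-(triethylsilyloxy)hex-5-enoic acid, via bis-silyl compound 9 (not isolated)
Conditions: TESOTf (2.3 equiv), 2,6-lutidine, CH2Cl2, 0 °C; then THF–H2O, rt
Reagents that add atoms: triethylsilyl triflate CC[Si](CC)(CC)OS(=O)(=O)C(F)(F)F
Why: The silyl triflate silylates both the tertiary alcohol and the acid, and water then hydrolyses only the far more labile silyl ester, leaving the tertiary TES ether that blocks tetronic acid formation at the β-keto ester stage.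

Step 8
Reactants: 10 (S)-2-methyl-2-(triethylsilyloxy)hex-5-enoic acid
Product: 12 allyl (S)-4-methyl-3-oxo-4-(triethylsilyloxy)oct-7-enoate (fragment R), via acyl imidazole 11 (not isolated)
Conditions: CDI, THF, rt; then LiCH2CO2allyl (allyl acetate, LDA, 3.3 equiv each), THF, −78 °C; aq. work-up
Reagents that add atoms: allyl acetate CC(=O)OCC=C; 1,1'-carbonyldiimidazole O=C(n1ccnc1)n1ccnc1 (imidazolyl group of 11 only)
Why: In this crossed Claisen-type condensation the acyl imidazole has no α-hydrogen and is attacked at −78 °C by the preformed ester enolate faster than the enolate self-condenses, and deprotonation of the β-keto ester formed makes the acylation irreversible.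

Step 9
Reactants: 8 fragment L enal; 12 fragment R β-keto ester
Product: 13 methyl (2S,5R,8S)-6-(allyloxycarbonyl)-2-(tert-butyldimethylsilyloxy)-2,8-dimethyl-7-oxo-5-(2-oxoethyl)-8-(triethylsilyloxy)dodec-11-enoate (epimers at chain C6 = C14)
Conditions: (S)-α,α-diphenylprolinol trimethylsilyl ether (15 mol%), PhCO2H (15 mol%), toluene, 4 °C → rt
Reagents that add atoms: none
Why: In this iminium-catalysed asymmetric Michael addition (Jørgensen–Hayashi catalyst) the CPh2(OTMS) group shields one face of the E-iminium ion of 8, so the enol of 12 attacks C1 from the open face and forms C1–C14 with the C1 configuration of the target (labelled R here only because of CIP ranking), while the quaternary C12 rules out a follow-up aldol cyclisation.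

Step 10
Reactants: 13 Michael adduct
Product: 15 methyl (2S,5R,8S)-2-(tert-butyldimethylsilyloxy)-2,8-dimethyl-7-oxo-5-(2-oxoethyl)-8-(triethylsilyloxy)dodec-11-enoate, via keto acid 14 (not isolated)
Conditions: Pd(OAc)2 (5 mol%), PPh3 (20 mol%), HCO2H, Et3N, THF, rt
Reagents that add atoms: none
Why: In this Tsuji deallylation, zerovalent palladium formed in situ ionises the allyl ester, formate reduces the π-allyl unit to propene, and the freed β-keto acid loses CO2 at room temperature under near-neutral conditions that leave aldehyde, silyl ethers and C1 untouched while erasing the C14 stereocentre.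

Step 11
Reactants: 15 keto aldehyde
Product: 16 methyl (2S,5R,7S,8S)-2-(tert-butyldimethylsilyloxy)-7-hydroxy-5-(2-hydroxyethyl)-2,8-dimethyl-8-(triethylsilyloxy)dodec-11-enoate
Conditions: (R)-Me-CBS oxazaborolidine (0.5 equiv), catecholborane (3 equiv), toluene, −78 → −30 °C; aq. work-up
Reagents that add atoms: none
Why: In this Corey–Bakshi–Shibata reduction the (R)-oxazaborolidine binds the ketone with the quaternary C12 side as the large group and delivers hydride to one face, giving the (13S)-alcohol under reagent control, while the aldehyde is reduced at the same time and catecholborane does not hydroborate the alkene at low temperature.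

Step 12
Reactants: 16 diol
Product: 17 methyl (2S,5R,7S,8S)-2-(tert-butyldimethylsilyloxy)-5-[2-(tert-butyldiphenylsilyloxy)ethyl]-7-hydroxy-2,8-dimethyl-8-(triethylsilyloxy)dodec-11-enoate
Conditions: TBDPSCl (1.05 equiv), imidazole, CH2Cl2, 0 °C
Reagents that add atoms: tert-butyldiphenylsilyl chloride CC(C)(C)[Si](Cl)(c1ccccc1)c1ccccc1
Why: This silylation is sterically controlled, since the bulky chlorosilane reacts only with the primary C16 alcohol and leaves the neopentyl-like secondary C13–OH free.

Step 13
Reactants: 17 secondary alcohol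
Product: 18 methyl (2S,5R,7S,8S)-2-(tert-butyldimethylsilyloxy)-5-[2-(tert-butyldiphenylsilyloxy)ethyl]-2,8-dimethyl-7-(methylsulfonyloxy)-8-(triethylsilyloxy)dodec-11-enoate
Conditions: MsCl, Et3N, CH2Cl2, −10 °C
Reagents that add atoms: methanesulfonyl chloride CS(=O)(=O)Cl
Why: Sulfonylation through sulfene is fast even for hindered secondary alcohols and turns the only free hydroxyl (C13) into a leaving group with retention.

Step 14
Reactants: 18 mesylate
Product: 20 methyl (2S,5R,7R,8S)-2-(tert-butyldimethylsilyloxy)-5-[2-(tert-butyldiphenylsilyloxy)ethyl]-7,8-epoxy-2,8-dimethyldodec-11-enoate, via hydroxy mesylate 19 (not isolated)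
Conditions: CSA (10 mol%), MeOH–CH2Cl2, 0 °C → rt; then K2CO3, rt
Reagents that add atoms: none
Why: Acidic methanolysis removes only the TES ether (tertiary TBS and primary TBDPS ethers react far more slowly), and carbonate then triggers an intramolecular Williamson SN2 closure with inversion at C13 (S → R) and retention at C12, giving the oxirane with C11 and C14 cis as in the target.

Step 15
Reactants: 20 epoxy alkene
Product: 21 methyl (2S,5R,7R,8S,11E)-2-(tert-butyldimethylsilyloxy)-5-[2-(tert-butyldiphenylsilyloxy)ethyl]-7,8-epoxy-2,8,12-trimethyl-13-oxotridec-11-enoate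
Conditions: methacrolein (10 equiv), second-generation Hoveyda–Grubbs catalyst (5 mol%), CH2Cl2, 40 °C
Reagents that add atoms: methacrolein C=C(C)C=O
Why: Olefin cross metathesis with methacrolein gives the trisubstituted enal as the E isomer (formyl trans to the chain), fixing the C8=C9 geometry, and epoxide, ester and silyl ethers are inert to the ruthenium carbene.

Step 16
Reactants: 21 enal
Product: 22 methyl (2S,5R,7R,8S,11E)-2-(tert-butyldimethylsilyloxy)-5-[2-(tert-butyldiphenylsilyloxy)ethyl]-7,8-epoxy-13-hydroxy-2,8,12-trimethyltridec-11-enoate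
Conditions: NaBH4, MeOH, −20 °C
Reagents that add atoms: none
Why: Borohydride 1,2-reduction of the α-methyl enal is much faster than any attack on the hindered ester or the epoxide.

Step 17
Reactants: 22 allylic alcohol ester
Product: 23 (3S,6R,8R,9S,12E)-3-(tert-butyldimethylsilyloxy)-6-[2-(tert-butyldiphenylsilyloxy)ethyl]-8,9-epoxy-14-hydroxy-3,9,13-trimethyl-1-(phenylsulfonyl)tetradec-12-en-2-one
Conditions: PhSO2CH3, n-BuLi (4 equiv each), THF, −78 → 0 °C; aq. work-up
Reagents that add atoms: methyl phenyl sulfone CS(=O)(=O)c1ccccc1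
Why: Claisen-type acylation of the sulfonyl carbanion by the non-enolisable, inductively activated α-silyloxy ester stops at the ketone because the product is deprotonated at once, and one extra equivalent of carbanion covers the free allylic alcohol.

Step 18
Reactants: 23 β-keto sulfone alcohol
Product: 24 (3S,6R,8R,9S,12E)-14-bromo-3-(tert-butyldimethylsilyloxy)-6-[2-(tert-butyldiphenylsilyloxy)ethyl]-8,9-epoxy-3,9,13-trimethyl-1-(phenylsulfonyl)tetradec-12-en-2-one
Conditions: CBr4, PPh3, CH2Cl2, −20 °C
Reagents that add atoms: carbon tetrabromide BrC(Br)(Br)Br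
Why: In this Appel reaction, SN2 displacement of the oxyphosphonium ion converts the primary allylic alcohol into the bromide under neutral conditions without allylic transposition or loss of E geometry.

Step 19
Reactants: 24 bromo β-keto sulfone
Product: 25 (1R,4S,8E,12S,13R)-4-(tert-butyldimethylsilyloxy)-1-[2-(tert-butyldiphenylsilyloxy)ethyl]-12,13-epoxy-4,8,12-trimethyl-6-(phenylsulfonyl)cyclotetradec-8-en-5-one (C6 epimers, target labels)
Conditions: Cs2CO3 (5 equiv), MeCN, 40 °C, syringe-pump addition of 24 (final 1 mM)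
Reagents that add atoms: none
Why: High-dilution intramolecular SN2 C-alkylation of the soft caesium β-keto sulfone enolate by the primary allylic bromide closes the 14-membered carbocycle at C6–C7, a macrocyclisation type well proven for stabilised carbanion/allylic halide pairs.

Step 20
Reactants: 25 macrocyclic β-keto sulfone
Product: 26 (1R,4S,8E,12S,13R)-4-(tert-butyldimethylsilyloxy)-1-[2-(tert-butyldiphenylsilyloxy)ethyl]-12,13-epoxy-4,8,12-trimethylcyclotetradec-8-en-5-one
Conditions: freshly prepared aluminium amalgam Al(Hg), THF–H2O 9:1, 0 °C → rt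
Reagents that add atoms: none
Why: In this reductive desulfonylation, electron transfer to the β-keto sulfone expels sulfinate and protonation of the enolate gives the C6 methylene, which removes the C6 stereocentre while the isolated epoxide, alkene and silyl ethers are not reduced.

Step 21
Reactants: 26 bis-silyl ether
Product: 27 (1R,4S,8E,12S,13R)-12,13-epoxy-4-hydroxy-1-(2-hydroxyethyl)-4,8,12-trimethylcyclotetradec-8-en-5-one
Conditions: TBAF, AcOH (1:1, 4 equiv), THF, rt → 40 °C
Reagents that add atoms: none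
Why: Fluoride-driven Si–O cleavage removes both silyl ethers, and the acetic acid buffer keeps alkoxide basicity low so that the epoxide and the α-hydroxy ketone survive.

Step 22
Reactants: 27 diol
Product: 28 [(1S,4S,8E,12S,13R)-12,13-epoxy-4-hydroxy-4,8,12-trimethyl-5-oxocyclotetradec-8-en-1-yl]acetaldehyde
Conditions: Dess–Martin periodinane, NaHCO3, CH2Cl2, 0 °C → rt
Reagents that add atoms: none
Why: Dess–Martin oxidation converts the only oxidisable (primary) alcohol into the aldehyde, since the tertiary C4–OH is inert and bicarbonate protects the epoxide from acetic acid.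

Step 23
Reactants: 28 aldehyde
Product: 29 2-[(1S,4S,8E,12S,13R)-12,13-epoxy-4-hydroxy-4,8,12-trimethyl-5-oxocyclotetradec-8-en-1-yl]prop-2-enal
Conditions: aq. CH2O (37%), pyrrolidine (10 mol%), EtCO2H (10 mol%), i-PrOH, 45 °C
Reagents that add atoms: formaldehyde C=O
Why: In this organocatalytic Mannich-type α-methylenation an enamine forms only at the aldehyde, and addition to the formaldehyde-derived iminium ion followed by β-elimination gives the 2-substituted acrolein without touching the ketone α-positions or C1.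

Step 24
Reactants: 29 enal
Product: 30 2-[(1S,4S,8E,12S,13R)-12,13-epoxy-4-hydroxy-4,8,12-trimethyl-5-oxocyclotetradec-8-en-1-yl]prop-2-enoic acid
Conditions: NaClO2, NaH2PO4, 2-methylbut-2-ene, t-BuOH–H2O, 0 °C → rt
Reagents that add atoms: sodium chlorite [Na+].[O-]Cl=O
Why: In this Pinnick oxidation chlorous acid oxidises only the aldehyde, and the mild buffer and the hypochlorite scavenger protect the epoxide and both alkenes.

Step 25
Reactants: 30 acrylic acid
Product: 31 methyl 2-[(1S,4S,8E,12S,13R)-12,13-epoxy-4-hydroxy-4,8,12-trimethyl-5-oxocyclotetradec-8-en-1-yl]prop-2-enoate (CNP0154954.4)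
Conditions: TMSCHN2, toluene–MeOH, 0 °C
Reagents that add atoms: (trimethylsilyl)diazomethane C[Si](C)(C)C=[N+]=[N-]
Why: In this diazoalkane esterification the reagent is protonated only by the carboxylic acid, so the methyl ester forms under neutral conditions without conjugate addition or epoxide opening.

## Compound list
1 | 2-methylprop-2-en-1-ol | C=C(C)CO | starting material
2 | (R)-(2-methyloxiran-2-yl)methanol | C[C@@]1(CO)CO1 | intermediate
3 | (S)-2-methylhex-5-ene-1,2-diol | C=CCC[C@](C)(O)CO | intermediate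
4 | (S)-2-hydroxy-2-methylhex-5-enal (not isolated) | C=CCC[C@](C)(O)C=O | intermediate
5 | (S)-2-hydroxy-2-methylhex-5-enoic acid | C=CCC[C@](C)(O)C(=O)O | intermediate
6 | methyl (S)-2-hydroxy-2-methylhex-5-enoate | C=CCC[C@](C)(O)C(=O)OC | intermediate
7 | methyl (S)-2-(tert-butyldimethylsilyloxy)-2-methylhex-5-enoate | C=CCC[C@](C)(O[Si](C)(C)C(C)(C)C)C(=O)OC | intermediate
8 | methyl (2S,5E)-2-(tert-butyldimethylsilyloxy)-2-methyl-7-oxohept-5-enoate (fragment L) | O=C/C=C/CC[C@](C)(O[Si](C)(C)C(C)(C)C)C(=O)OC | intermediate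
9 | triethylsilyl (S)-2-methyl-2-(triethylsilyloxy)hex-5-enoate (not isolated) | C=CCC[C@](C)(O[Si](CC)(CC)CC)C(=O)O[Si](CC)(CC)CC | intermediate
10 | (S)-2-methyl-2-(triethylsilyloxy)hex-5-enoic acid | C=CCC[C@](C)(O[Si](CC)(CC)CC)C(=O)O | intermediate
11 | (S)-1-(imidazol-1-yl)-2-methyl-2-(triethylsilyloxy)hex-5-en-1-one (not isolated) | C=CCC[C@](C)(O[Si](CC)(CC)CC)C(=O)n1ccnc1 | intermediate
12 | allyl (S)-4-methyl-3-oxo-4-(triethylsilyloxy)oct-7-enoate (fragment R) | C=CCC[C@](C)(O[Si](CC)(CC)CC)C(=O)CC(=O)OCC=C | intermediate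
13 | Michael adduct, (1R,4S,12S), C14 epimers | COC(=O)[C@@](C)(O[Si](C)(C)C(C)(C)C)CC[C@H](CC=O)C(C(=O)OCC=C)C(=O)[C@](C)(CCC=C)O[Si](CC)(CC)CC | intermediate
14 | β-keto acid from 13 (not isolated) | COC(=O)[C@@](C)(O[Si](C)(C)C(C)(C)C)CC[C@H](CC=O)C(C(=O)O)C(=O)[C@](C)(CCC=C)O[Si](CC)(CC)CC | intermediate
15 | keto aldehyde, (1R,4S,12S) | COC(=O)[C@@](C)(O[Si](C)(C)C(C)(C)C)CC[C@H](CC=O)CC(=O)[C@](C)(CCC=C)O[Si](CC)(CC)CC | intermediate
16 | C13,C16-diol, (1R,4S,12S,13S) | COC(=O)[C@@](C)(O[Si](C)(C)C(C)(C)C)CC[C@H](CCO)C[C@H](O)[C@](C)(CCC=C)O[Si](CC)(CC)CC | intermediate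
17 | C16 TBDPS ether, C13 alcohol, (1R,4S,12S,13S) | COC(=O)[C@@](C)(O[Si](C)(C)C(C)(C)C)CC[C@H](CCO[Si](c1ccccc1)(c1ccccc1)C(C)(C)C)C[C@H](O)[C@](C)(CCC=C)O[Si](CC)(CC)CC | intermediate
18 | C13 mesylate, (1R,4S,12S,13S) | COC(=O)[C@@](C)(O[Si](C)(C)C(C)(C)C)CC[C@H](CCO[Si](c1ccccc1)(c1ccccc1)C(C)(C)C)C[C@H](OS(C)(=O)=O)[C@](C)(CCC=C)O[Si](CC)(CC)CC | intermediate
19 | C12 alcohol C13 mesylate (not isolated) | COC(=O)[C@@](C)(O[Si](C)(C)C(C)(C)C)CC[C@H](CCO[Si](c1ccccc1)(c1ccccc1)C(C)(C)C)C[C@H](OS(C)(=O)=O)[C@](C)(CCC=C)O | intermediate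
20 | C12–C13 epoxide, (1R,4S,12S,13R) | COC(=O)[C@@](C)(O[Si](C)(C)C(C)(C)C)CC[C@H](CCO[Si](c1ccccc1)(c1ccccc1)C(C)(C)C)C[C@H]1O[C@@]1(C)CCC=C | intermediate
21 | (8E)-C7 enal | COC(=O)[C@@](C)(O[Si](C)(C)C(C)(C)C)CC[C@H](CCO[Si](c1ccccc1)(c1ccccc1)C(C)(C)C)C[C@H]1O[C@@]1(C)CC/C=C(\C)C=O | intermediate
22 | (8E)-C7 allylic alcohol | COC(=O)[C@@](C)(O[Si](C)(C)C(C)(C)C)CC[C@H](CCO[Si](c1ccccc1)(c1ccccc1)C(C)(C)C)C[C@H]1O[C@@]1(C)CC/C=C(\C)CO | intermediate
23 | C5/C6 β-keto sulfone, C7 alcohol | O=S(=O)(c1ccccc1)CC(=O)[C@@](C)(O[Si](C)(C)C(C)(C)C)CC[C@H](CCO[Si](c1ccccc1)(c1ccccc1)C(C)(C)C)C[C@H]1O[C@@]1(C)CC/C=C(\C)CO | intermediate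
24 | C5/C6 β-keto sulfone, C7 bromide | O=S(=O)(c1ccccc1)CC(=O)[C@@](C)(O[Si](C)(C)C(C)(C)C)CC[C@H](CCO[Si](c1ccccc1)(c1ccccc1)C(C)(C)C)C[C@H]1O[C@@]1(C)CC/C=C(\C)CBr | intermediate
25 | macrocyclic β-keto sulfone (C6 epimers) | O=S(=O)(c1ccccc1)C2C(=O)[C@@](C)(O[Si](C)(C)C(C)(C)C)CC[C@H](CCO[Si](c1ccccc1)(c1ccccc1)C(C)(C)C)C[C@H]1O[C@@]1(C)CC/C=C(\C)C2 | intermediate
26 | macrocyclic ketone, bis-silyl ether | C2C(=O)[C@@](C)(O[Si](C)(C)C(C)(C)C)CC[C@H](CCO[Si](c1ccccc1)(c1ccccc1)C(C)(C)C)C[C@H]1O[C@@]1(C)CC/C=C(\C)C2 | intermediate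
27 | macrocyclic diol | C2C(=O)[C@@](C)(O)CC[C@H](CCO)C[C@H]1O[C@@]1(C)CC/C=C(\C)C2 | intermediate
28 | macrocyclic C16 aldehyde | C2C(=O)[C@@](C)(O)CC[C@H](CC=O)C[C@H]1O[C@@]1(C)CC/C=C(\C)C2 | intermediate
29 | macrocyclic 2-substituted acrolein | C2C(=O)[C@@](C)(O)CC[C@H](C(=C)C=O)C[C@H]1O[C@@]1(C)CC/C=C(\C)C2 | intermediate
30 | macrocyclic acrylic acid | C2C(=O)[C@@](C)(O)CC[C@H](C(=C)C(=O)O)C[C@H]1O[C@@]1(C)CC/C=C(\C)C2 | intermediate
31 | CNP0154954.4 | C=C(C(=O)OC)[C@H]1CC[C@](C)(O)C(=O)CC/C(C)=C/CC[C@]2(C)O[C@@H]2C1 | target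

## Step count and risks
Total steps: 25. Longest linear sequence: 23 (steps 1–6, then 9–25).

**Stereocentres.** C4 and C12 are set in step 1. C1 is set in step 9. C13 is set in step 11 and inverted in step 14. The C8=C9 geometry is set in step 15. Both halves come from the same acid 5 of about 94% ee. The minor enantiomer therefore ends up mainly in diastereomers of 13–17, which are removed by chromatography.

**Risk 1, step 9 (fragment union).** The hindered keto ester 12 may add slowly, or the adduct may be lost to lactol or retro-Michael chemistry.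
- The fallback sets out from 12 and 8 and returns at 15.
- Compound 12 is first deallylated and decarboxylated (Pd(OAc)2, PPh3, HCO2H, Et3N) to (S)-3-methyl-3-(triethylsilyloxy)hept-6-en-2-one F1.
- F1 can enolise on one side only. It is converted (LDA, TMSCl, −78 °C) into (S)-3-methyl-3-(triethylsilyloxy)-2-(trimethylsilyloxy)hepta-1,6-diene F2.
- F2 is then added to enal 8 in an organocatalytic Mukaiyama–Michael reaction with (2S,5S)-5-benzyl-2-tert-butyl-3-methylimidazolidin-4-one as its 2,4-dinitrobenzoic acid salt. This catalyst exposes the same enal face as the prolinol ether.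
- Hydrolytic loss of the silyl group gives keto aldehyde 15 directly, so no decarboxylation is needed after the coupling.

**Risk 2, step 11 (C13 configuration at a very hindered ketone).** If reagent control is slow or incomplete, stereocontrol is replaced by separation and recycling.
- The fallback sets out from 15 and returns at 17.
- NaBH4 in MeOH reduces both carbonyl groups of 15. This gives 16 together with methyl (2S,5R,7R,8S)-2-(tert-butyldimethylsilyloxy)-7-hydroxy-5-(2-hydroxyethyl)-2,8-dimethyl-8-(triethylsilyloxy)dodec-11-enoate F3.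
- Selective silylation as in step 12 gives 17 and its C13 epimer, methyl (2S,5R,7R,8S)-2-(tert-butyldimethylsilyloxy)-5-[2-(tert-butyldiphenylsilyloxy)ethyl]-7-hydroxy-2,8-dimethyl-8-(triethylsilyloxy)dodec-11-enoate F4. The two are separated on silica.
- F4 is oxidised with Dess–Martin periodinane to methyl (2S,5R,8S)-2-(tert-butyldimethylsilyloxy)-5-[2-(tert-butyldiphenylsilyloxy)ethyl]-2,8-dimethyl-7-oxo-8-(triethylsilyloxy)dodec-11-enoate F5.
- F5 is reduced again, so the material is funnelled into 17.

**Risk 3, step 19 (macrocyclisation).** Oligomers or O-alkylation may compete.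
- The fallback sets out from 23 and returns at 25.
- The allylic alcohol 23 is converted (ClCO2Me, pyridine, 0 °C) into the C7 allylic methyl carbonate of the β-keto sulfone F6.
- F6 is cyclised by Tsuji–Trost allylic alkylation (Pd2(dba)3·CHCl3, dppe, THF, 60 °C, 2 mM).
- Zerovalent palladium ionises the carbonate, and the methoxide released deprotonates the keto sulfone.
- The soft carbanion attacks the less hindered C7 terminus of the π-allyl complex with the E geometry kept, giving 25 without added base and without handling an allylic bromide.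

## Further compounds
F1 | step 9 | (S)-3-methyl-3-(triethylsilyloxy)hept-6-en-2-one | CC(=O)[C@](C)(CCC=C)O[Si](CC)(CC)CC
F2 | step 9 | (S)-3-methyl-3-(triethylsilyloxy)-2-(trimethylsilyloxy)hepta-1,6-diene | C=C(O[Si](C)(C)C)[C@](C)(CCC=C)O[Si](CC)(CC)CC
F3 | step 11 | methyl (2S,5R,7R,8S)-2-(tert-butyldimethylsilyloxy)-7-hydroxy-5-(2-hydroxyethyl)-2,8-dimethyl-8-(triethylsilyloxy)dodec-11-enoate | COC(=O)[C@@](C)(O[Si](C)(C)C(C)(C)C)CC[C@H](CCO)C[C@@H](O)[C@](C)(CCC=C)O[Si](CC)(CC)CC
F4 | step 11 | methyl (2S,5R,7R,8S)-2-(tert-butyldimethylsilyloxy)-5-[2-(tert-butyldiphenylsilyloxy)ethyl]-7-hydroxy-2,8-dimethyl-8-(triethylsilyloxy)dodec-11-enoate | COC(=O)[C@@](C)(O[Si](C)(C)C(C)(C)C)CC[C@H](CCO[Si](c1ccccc1)(c1ccccc1)C(C)(C)C)C[C@@H](O)[C@](C)(CCC=C)O[Si](CC)(CC)CC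
F5 | step 11 | methyl (2S,5R,8S)-2-(tert-butyldimethylsilyloxy)-5-[2-(tert-butyldiphenylsilyloxy)ethyl]-2,8-dimethyl-7-oxo-8-(triethylsilyloxy)dodec-11-enoate | COC(=O)[C@@](C)(O[Si](C)(C)C(C)(C)C)CC[C@H](CCO[Si](c1ccccc1)(c1ccccc1)C(C)(C)C)CC(=O)[C@](C)(CCC=C)O[Si](CC)(CC)CC
F6 | step 19 | C7 allylic methyl carbonate of the β-keto sulfone | O=S(=O)(c1ccccc1)CC(=O)[C@@](C)(O[Si](C)(C)C(C)(C)C)CC[C@H](CCO[Si](c1ccccc1)(c1ccccc1)C(C)(C)C)C[C@H]1O[C@@]1(C)CC/C=C(\C)COC(=O)OC
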